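**Retrosynthetic overview**
1. Target 16 ⇐ desilylation and desulfurisation of oxocene spiro-dithiane 14; C15 carries the dithiane as a removable activating group.
2. Key disconnection: the O–C19 and C15–C16 bonds of the oxocene, cut as a [4+4] double alkylation of the O13/C15 dianion of hydroxy-dithiane 7 with (Z)-1-bromo-4-chloro-2-methylbut-2-ene 11. Enabling feature: the ether oxygen on C13 and the methylene C15 on C14 sit 1,3 and trans-diequatorial on ring C, and the four ring atoms between them (C16, C17 with its methyl, C18, C19) are a cis-2-methylbut-2-ene-1,4-diyl (isoprene) unit.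
3. 7 ⇐ sulfone 5 ⇐ radical 6-exo closure of ring C (C8–C14) in vinyl sulfone 4, itself from (+)-larixol 1 by cross-metathesis; larixol supplies rings A and B and C5, C6, C9, C10, C13.
4. Ring order: A/B (from 1) → C (step 3) → oxocene (step 9).

Key step: step 9

Remark on numbering: the tricycle is numbered as an isocopalane (ring C = C8, C9, C11–C14; methyls on C4, C8, C10, C13; C15 = CH2 on C14). C16–C19 are the four added ring carbons counted from C15 to the oxygen; C17 bears the methyl.
Remark on configuration: the target (5S,6S,8R,9R,10R,13S,14S) corresponds to 5α-H, 6α-OH, 8β-Me, 9α-H, 10β-Me, 13α-O/13β-Me, 14α-H.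
Assumption: (+)-larixol is taken as commercially available (13S)-labda-8(17),14-diene-6α,13-diol; its five stereocentres map unchanged onto C5, C6, C9, C10 and C13 of the target.

**Step 1**
Reactants: 1 (+)-larixol
Product: 2 6-O-TBS-larixol [(13S)-6α-(tert-butyldimethylsilyloxy)labda-8(17),14-dien-13-ol]
Conditions: TBSCl, imidazole, DMAP (cat.), DMF, 40 °C
Reagents that add atoms: tert-butyldimethylsilyl chloride, CC(C)(C)[Si](C)(C)Cl
Why: Silyl ether formation should be selective for the secondary 6α-hydroxyl, since the tertiary allylic 13-hydroxyl does not react with TBSCl/imidazole.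

**Step 2**
Reactants: 2 6-O-TBS-larixol; 3 phenyl vinyl sulfone
Product: 4 (13S,14E)-6α-TBSO-15-(phenylsulfonyl)labda-8(17),14-dien-13-ol
Conditions: second-generation Hoveyda–Grubbs catalyst (5 mol %), CH2Cl2, 40 °C
Reagents that add atoms: none
Why: Olefin cross-metathesis of the monosubstituted vinyl group with the electron-poor vinyl sulfone should give the E-vinyl sulfone, while the hindered 1,1-disubstituted exocyclic olefin stays out of the reaction.

**Step 3**
Reactants: 4 vinyl sulfone
Product: 5 6α-TBSO-15-(phenylsulfonyl)isocopalan-13α-ol (rings A/B/C trans-anti-trans; 8β-Me; 13β-Me; 14α-H)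
Conditions: Fe(acac)3 (30 mol %), PhSiH3, EtOH–(CH2OH)2 (5:1), 60 °C
Reagents that add atoms: none
Why: Hydrogen-atom-transfer-initiated reductive radical conjugate addition (Mukaiyama/Baran-type olefin coupling, Giese cyclisation): the iron hydride gives H• to C17, the tertiary C8 radical adds 6-exo-trig to C14 of the vinyl sulfone through a chair transition state on the α-face of C8 (anti to the axial C10 methyl, hence 8β-Me and trans B/C fusion) with the sulfonylmethylene pseudo-equatorial (14α-H), and the α-sulfonyl radical is reduced by divalent iron and protonated by ethanol.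

**Step 4**
Reactants: 5 tricyclic hydroxy sulfone
Product: 6 6α-TBSO-13α-hydroxyisocopalan-15-al
Conditions: n-BuLi (2.2 equiv), THF, −78 °C; (Me3SiO)2, −78 → 0 °C; aq NH4Cl
Reagents that add atoms: bis(trimethylsilyl) peroxide, C[Si](C)(C)OO[Si](C)(C)C
Why: Oxidative desulfonylation: the α-sulfonyl carbanion of the alkoxide/carbanion dianion is silyloxylated at C15 and the α-silyloxy sulfone collapses with loss of benzenesulfinate to the aldehyde, with no new stereocentre and the equatorial C14 substituent retained.

**Step 5**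
Reactants: 6 β-hydroxy aldehyde
Product: 7 2-substituted 1,3-dithiane of 6 (C15 = dithiane C2; 13α-OH free)
Conditions: HS(CH2)3SH, BF3·OEt2 (20 mol %), CH2Cl2, −30 °C
Reagents that add atoms: propane-1,3-dithiol, SCCCS
Why: Lewis-acid-catalysed dithioacetalisation turns C15 into a carbon with a single, weakly acidic hydrogen and should leave the silyl ether and the tertiary alcohol intact at low temperature.

**Step 6**
Reactants: 8 3-methylfuran-2(5H)-one
Product: 9 methyl (Z)-4-chloro-2-methylbut-2-enoate
Conditions: SOCl2, MeOH, 0 → 40 °C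
Reagents that add atoms: thionyl chloride, O=S(Cl)Cl; methanol, CO
Why: Acid-mediated lactone ring-opening: chloride attacks the protonated butenolide at the allylic O–CH2 carbon (SN2) and the acid is esterified, so the cis relation of CH2Cl and the carboxyl carbon is carried over from the ring.

**Step 7**
Reactants: 9 chloro ester
Product: 10 (Z)-4-chloro-2-methylbut-2-en-1-ol
Conditions: i-Bu2AlH (2.2 equiv), CH2Cl2, −78 °C; aq potassium sodium tartrate
Reagents that add atoms: none
Why: Hydride (1,2-) reduction of the enoate to the allylic alcohol at −78 °C should spare the allylic chloride and the Z-olefin.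

**Step 8**
Reactants: 10 chloro alcohol
Product: 11 (Z)-1-bromo-4-chloro-2-methylbut-2-ene
Conditions: CBr4, PPh3, CH2Cl2, −20 °C
Reagents that add atoms: carbon tetrabromide, BrC(Br)(Br)Br
Why: Appel bromination under neutral conditions (SN2 on the alkoxyphosphonium) gives the Z-unit with leaving groups of different reactivity at its two ends (Br at the future C16, Cl at the future C19).

**Step 9**
Reactants: 7 hydroxy-dithiane; 11 (Z)-1-bromo-4-chloro-2-methylbut-2-ene
Product: 14 6-O-TBS oxocene with C15 as spiro-1,3-dithiane, via dilithio dianion 12 (not isolated), via lithium chloro-alkoxide 13 (not isolated)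
Conditions: t-BuLi (2.1 equiv), THF–HMPA (10:1), −78 °C; 11, −78 °C; then 40 °C
Reagents that add atoms: none
Why: t-BuLi removes the carbinol proton and then the dithiane C15–H (Corey–Seebach), the carbanion of 12 displaces the allylic bromide of 11 by SN2 (C15–C16), and on warming the lithium alkoxide of 13 displaces the allylic chloride at C19 in an intramolecular Williamson etherification (O–C19). Closest known reaction types: alkylation of oxido-substituted 2-lithio-1,3-dithianes, the double alkylation of 1,4-dinucleophiles with (Z)-1,4-dihalobut-2-enes to eight-membered rings, and oxocene closures by SN2 on (Z)-allylic chlorides. The one ring closed is the oxocene, by 8-exo-tet attack of O13 on C19, helped by the cis olefin and by the gem-disubstituted spiro C15. No new stereocentre arises: the ring olefin keeps the Z geometry stored in 11 (from butenolide 8), and C13 and C14 are untouched. Required selectivities are C before O (the dithianyl carbanion is far more nucleophilic than the lithium alkoxide) and bromide before chloride at −78 °C (this puts the methyl-bearing carbon next to C16). Also required are SN2 instead of SN2′ at C19 (SN2′ would need attack of the tertiary alkoxide on the fully substituted C17) and no five-membered carbocyclisation, which the alkylated C15 excludes because it has no hydrogen left.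

**Step 10**
Reactants: 14 oxocene spiro-dithiane
Product: 15 6-O-TBS ether of the target
Conditions: Raney Ni (W-2, acetone-deactivated), EtOH, 25–50 °C
Reagents that add atoms: none
Why: Raney nickel desulfurisation (Mozingo reduction) converts the dithioketal carbon C15 into CH2, and deactivated nickel should spare the trisubstituted ring olefin and the allylic ether.

**Step 11**
Reactants: 15 silyl ether
Product: 16 CNP0179324.1
Conditions: Bu4NF, THF, 50 °C; aq NH4Cl
Reagents that add atoms: none
Why: Fluoride-mediated desilylation frees the equatorial 6α-hydroxyl without touching any stereocentre.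

**Compound list**
1 | (+)-larixol, (13S)-labda-8(17),14-diene-6α,13-diol | O[C@@](C=C)(C)CC[C@@H]1[C@@]2(C)CCCC(C)(C)[C@@H]2[C@@H](O)CC1=C | starting material
2 | 6-O-TBS-larixol | O[C@@](C=C)(C)CC[C@@H]1[C@@]2(C)CCCC(C)(C)[C@@H]2[C@@H](O[Si](C)(C)C(C)(C)C)CC1=C | intermediate
3 | phenyl vinyl sulfone | C=CS(=O)(=O)c1ccccc1 | starting material
4 | (13S,14E)-6α-TBSO-15-(phenylsulfonyl)labda-8(17),14-dien-13-ol | O[C@@](/C=C/S(=O)(=O)c1ccccc1)(C)CC[C@@H]2[C@@]3(C)CCCC(C)(C)[C@@H]3[C@@H](O[Si](C)(C)C(C)(C)C)CC2=C | intermediate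
5 | 6α-TBSO-15-(phenylsulfonyl)isocopalan-13α-ol | O[C@@]2(C)CC[C@@H]3[C@@]4(C)CCCC(C)(C)[C@@H]4[C@@H](O[Si](C)(C)C(C)(C)C)C[C@@]3(C)[C@@H]2CS(=O)(=O)c1ccccc1 | intermediate
6 | 6α-TBSO-13α-hydroxyisocopalan-15-al | O[C@@]2(C)CC[C@@H]3[C@@]4(C)CCCC(C)(C)[C@@H]4[C@@H](O[Si](C)(C)C(C)(C)C)C[C@@]3(C)[C@@H]2C=O | intermediate
7 | 1,3-dithiane of 6 (C15 = dithiane C2) | O[C@@]2(C)CC[C@@H]3[C@@]4(C)CCCC(C)(C)[C@@H]4[C@@H](O[Si](C)(C)C(C)(C)C)C[C@@]3(C)[C@@H]2C1SCCCS1 | intermediate
8 | 3-methylfuran-2(5H)-one | CC1=CCOC1=O | starting material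
9 | methyl (Z)-4-chloro-2-methylbut-2-enoate | COC(=O)/C(C)=C\CCl | intermediate
10 | (Z)-4-chloro-2-methylbut-2-en-1-ol | OC/C(C)=C\CCl | intermediate
11 | (Z)-1-bromo-4-chloro-2-methylbut-2-ene | BrC/C(C)=C\CCl | intermediate
12 | dilithio dianion of 7 (O13 alkoxide, C15 carbanion) | [Li+].[Li+].[O-][C@@]2(C)CC[C@@H]3[C@@]4(C)CCCC(C)(C)[C@@H]4[C@@H](O[Si](C)(C)C(C)(C)C)C[C@@]3(C)[C@@H]2[C-]1SCCCS1 | intermediate
13 | lithium alkoxide of the C15-[(Z)-4-chloro-2-methylbut-2-enyl] dithiane | [Li+].[O-][C@@]2(C)CC[C@@H]3[C@@]4(C)CCCC(C)(C)[C@@H]4[C@@H](O[Si](C)(C)C(C)(C)C)C[C@@]3(C)[C@@H]2C1(SCCCS1)C/C(C)=C\CCl | intermediate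
14 | 6-O-TBS oxocene with C15 spiro-1,3-dithiane | C/C1=C/CO[C@@]2(C)CC[C@@H]3[C@@]4(C)CCCC(C)(C)[C@@H]4[C@@H](O[Si](C)(C)C(C)(C)C)C[C@@]3(C)[C@@H]2C5(SCCCS5)C1 | intermediate
15 | 6-O-TBS ether of the target | C/C1=C/CO[C@@]2(C)CC[C@@H]3[C@@]4(C)CCCC(C)(C)[C@@H]4[C@@H](O[Si](C)(C)C(C)(C)C)C[C@@]3(C)[C@@H]2CC1 | intermediate
16 | CNP0179324.1 | C/C1=C/CO[C@@]2(C)CC[C@@H]3[C@@]4(C)CCCC(C)(C)[C@@H]4[C@@H](O)C[C@@]3(C)[C@@H]2CC1 | target

**Step count and risks**
Total: 11 steps. Longest linear sequence: 8 steps (1–5, 9–11); the three-step preparation of 11 (steps 6–8) runs in parallel.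

Steps most likely to fail:

Step 9 (key step). Lithiation of the hindered dithiane may be incomplete. After C-alkylation, the lithium alkoxide may also fail to close the eight-membered ring and instead cause 1,4-elimination of HCl or intermolecular etherification. The fallback closes the ring by metathesis instead of O-alkylation. It sets out from 7: lithiation and alkylation with 3-bromo-2-methylpropene should give the C15-methallyl dithiane F1. O-allylation of the tertiary alcohol (KH, allyl bromide, THF) should give the allyl ether F2. Ring-closing metathesis with the second-generation Grubbs catalyst, forming C17=C18 (Z enforced by the ring), comes back to the route at 14.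

Step 3. The C8 radical may bond on the wrong face (cis B/C fusion) or be reduced before it cyclises. The fallback forms ring C by a cation–olefin cyclisation. It sets out from 2: dehydrative allylic sulfonylation (PhSO2H, Pd(PPh3)4 cat., THF) should give the linear (13E)-allylic sulfone F3. Proton-initiated cyclisation (SnCl4 with 2,6-dimethoxyphenol, CH2Cl2, −78 °C) through a chair–chair transition state should give the trans-fused tricyclic 12-ene sulfone F4. Mukaiyama hydration (Co(acac)2 cat., PhSiH3, O2) with oxygen capture on the α-face of the C13 radical comes back to the route at 5.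

Step 4. The β-hydroxy aldehyde may undergo retro-aldol cleavage or C14 epimerisation in the basic peroxide medium, or the carbanion may be over-oxidised. The fallback never frees the aldehyde. It sets out from 5: the dianion (n-BuLi, 2.2 equiv) is sulfenylated with PhSSPh to the α-phenylthio sulfone F5 (C15 epimers). Lewis-acid ionisation of the sulfinate (MgBr2·OEt2 or SnCl4, CH2Cl2, −40 °C) in the presence of propane-1,3-dithiol should trap the thionium ion and exchange to the dithiane, coming back to the route at 7.

**Further compounds**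
F1 | step 9 | C15-methallyl dithiane (13α-OH free) | O[C@@]2(C)CC[C@@H]3[C@@]4(C)CCCC(C)(C)[C@@H]4[C@@H](O[Si](C)(C)C(C)(C)C)C[C@@]3(C)[C@@H]2C1(SCCCS1)CC(C)=C
F2 | step 9 | 13-O-allyl ether of F1 | C=CCO[C@@]2(C)CC[C@@H]3[C@@]4(C)CCCC(C)(C)[C@@H]4[C@@H](O[Si](C)(C)C(C)(C)C)C[C@@]3(C)[C@@H]2C1(SCCCS1)CC(C)=C
F3 | step 3 | (13E)-6α-TBSO-labda-8(17),13-dien-15-yl phenyl sulfone | C/C(=C\CS(=O)(=O)c1ccccc1)CC[C@@H]2[C@@]3(C)CCCC(C)(C)[C@@H]3[C@@H](O[Si](C)(C)C(C)(C)C)CC2=C
F4 | step 3 | 6α-TBSO-isocopal-12-en-15-yl phenyl sulfone | CC2=CC[C@@H]3[C@@]4(C)CCCC(C)(C)[C@@H]4[C@@H](O[Si](C)(C)C(C)(C)C)C[C@@]3(C)[C@@H]2CS(=O)(=O)c1ccccc1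
F5 | step 4 | 15-phenylthio derivative of sulfone 5 (C15 epimers) | O[C@@]2(C)CC[C@@H]3[C@@]4(C)CCCC(C)(C)[C@@H]4[C@@H](O[Si](C)(C)C(C)(C)C)C[C@@]3(C)[C@@H]2C(Sc1ccccc1)S(=O)(=O)c1ccccc1
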